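## Numbering

Atom locants follow the target. Ring A is C1 (carries OH and C6), C2, C3 (carries C7), C4, C5 (carries ring B). C6 is the CH2OAc carbon. The side chain is C7(CH3)=C8–C9=C10–C11(CH3)2OOH. Ring B is C1′ (bonded to C5), C2′ (C=O), C3′=C4′, C5′ (CH3). "Down" means the face of ring A that carries C6, C7 and ring B in the target; the C1 hydroxyl is "up". "Endo" on the bridged lactones means syn to the lactone bridge, that is, down.

Compounds are numbered 1–33 in the order of the steps. Landmarks: 7 key-step precursor, 9 acceptor, 10 key-step product, 15 bridged lactone, 21 ring B enone, 26 methyl ketone, 32 deoxy precursor, 33 target.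

## Analysis of the target

Compound 33 has two five-membered rings joined by the single bond C5–C1′. Ring A is a cyclopentane with a tertiary alcohol and the acetoxymethyl carbon C6 on C1, the eight-carbon side chain on C3 and ring B on C5. Ring B is a 5-methylcyclopent-2-enone attached through C1′. The five stereocentres are 1R, 3S, 5S, 1′S and 5′R: on ring A, C6, C7 and ring B share one face and the hydroxyl has the other; on ring B the C5 substituent and the C5′ methyl are cis. The side chain holds a 7Z trisubstituted alkene conjugated to a 9E alkene and ends in a tertiary allylic hydroperoxide at C11. The hydroperoxide tolerates neither reductants, strong bases nor most metals. C1′ is epimerisable towards the more stable trans ring B. The primary acetate sits next to a free tertiary alcohol. The hard points are the relay of configuration from ring A to ring B across one rotatable bond, the Z geometry at C7=C8, and the late introduction of the peroxide. The strategy rests on ring A: C1 is an oxygenated quaternary carbon with a one-carbon branch, flanked by C2H2 and the stereogenic C5, and C3 lies between two CH2 groups. That is the pattern of a methylenecyclopentane C1=C6 built from a three-carbon unit C2–C1(=C6)–C5 and a two-carbon acceptor C3=C4.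

## Retrosynthetic reasoning

**C11–O bond.** The hydroperoxide is removed first, giving the skipped diene 32. No other step of the route tolerates a peroxide, so it must come last. The forward reaction is a Schenck ene photooxygenation that has to place oxygen on C11, take hydrogen from C9 and move the C10=C11 double bond to C9=C10 with E geometry.

**C3′=C4′ unsaturation and the acetate.** The enone of 32 is traced to the silyl enol ether 31 (Saegusa–Ito oxidation), and the acetate to the diol 30. The ring B ketone therefore travels as its kinetic enol ether from 25 onwards. This shields the carbonyl from nucleophiles and removes the acidic hydrogen pathway that would epimerise C1′. The forward steps must acetylate the primary C6 hydroxyl beside the tertiary one and dehydrogenate only towards C4′.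

**C7=C8 bond.** Cutting the trisubstituted alkene of 30 gives the methyl ketone 26 and the ylide 29 from the phosphonium salt 28. The cut is made here because the salt delivers C8–C11 with the terminal alkene already in place. The forward Wittig reaction has to favour the Z isomer, in which the ring and C9 are cis.

**C7–CH3 bond and the C6–O–C7 bridge.** Ketone 26 and its C6 hydroxyl arise together when a methyl nucleophile opens the lactone 25. The lactone is the stereochemical device of the route: a bridge from C6 to C7 can exist only when both are on the same face, so it defines C3 and protects C6 and C7 at once.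

**Ring B.** The enol ether 25 comes from ketone 23, and this from the silyl ether 22. The two C–H bonds at C1′ and C5′ of 22 are cut back to the tetrasubstituted enone 21 (cis hydrogenation). The C1′=C5′ bond of 21 is cut to the 1,4-diketone 20 (aldol condensation), and the C2′–C3′ bond of 20 to aldehyde 18 and but-3-en-2-one 19 (Stetter reaction). Aldehyde 18 comes from the terminal alkyne 17, so C1′ and C2′ are the two alkyne carbons of 15. This annulation needs only a two-carbon handle on C5, and an alkyne is inert through the early steps.

**C3–H bond.** Lactone 15 is traced to the lactone acid 13 by decarboxylation. A Krapcho decarboxylation is not used here: on the bridged lactone it would need an enolate at the bridgehead C3, which Bredt's rule forbids. A radical decarboxylation has no such limit. Acid 13 comes from the diol diester 11, in which the C6 hydroxyl can reach only the ester on its own face.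

**C1–O and C6–O bonds.** Diol 11 comes from the exocyclic alkene of 10 by dihydroxylation. The forward step must add both oxygens anti to the C5 substituent.

**C4–C5 and C2–C3 bonds (key disconnection).** Alkene 10 is cut into the silyl acetate 7 and the methylenemalonate 9. All five ring carbons and the anchors for C6, C7 and ring B arrive in one step. The two equal esters keep C3 non-stereogenic, so only C5 has to be controlled, by the ligand on palladium.

**Fragments.** Acetate 7 comes from alcohol 6, which is cut between the vinyl carbon and the carbinol carbon into bromide 4 (as its Grignard reagent 5) and ynal 3, made from alkyne 1. Acceptor 9 comes from malonate 8 by methylenation.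

## Alternatives that were turned down

**Alternative 1:** Ring B would be cut at C4′–C5′, C1′–C2′ and C2′–C3′. In the forward sense the (Z)-propenyl compound A2, ethyne A3 and carbon monoxide A4 would combine on cobalt in a three-component Pauson–Khand reaction to give the enone A1. This is stronger than the chosen route on ring B step economy: one step delivers the C3′=C4′ enone directly, where the chosen route needs five operations. The cis relation of C1′ and C5′ would follow from the Z alkene geometry. Against it, intermolecular Pauson–Khand reactions of unstrained acyclic 1,2-disubstituted alkenes are slow and poorly regioselective, which is why A2 carries a sulfur ligand on the C1 oxygen. The facial sense relative to C5 would rest on that chelate alone. The side-chain alkenes of A2 compete for cobalt, and the propenyl group can isomerise. Ring A with its three stereocentres would still have to be made separately. The chosen strategy offers in its place polar, well-understood bond formations for ring B and a catalytic asymmetric construction of ring A.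

**Alternative 2:** Ring A would be cut at C2–C3 and C1–C5. A phosphine would add to the allenoate A6 and the resulting zwitterion would add across the acetoxyacrylate A7 to give the cyclopentene A5. On one point this is stronger: the oxygenated quaternary C1 and C5 are formed in the ring-forming step, so the facial problem of a later dihydroxylation does not arise. The furan is a stable mask for the same 1,4-diketone that the chosen route makes by a Stetter reaction. Against it, a γ-substituted allenoate and a 1,1-disubstituted acceptor must combine with control of α- against γ-addition and of a quaternary centre next to a tertiary one. C3 emerges as an enoate carbon, so it needs a later face-selective reduction. The two esters of A5 (the future C6 and C7) are at the same oxidation level and must be told apart. In the chosen route C6 appears as a hydroxymethyl group and C3 is fixed by a bridge that cannot form the wrong way.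

**Alternative 3:** Ring A would be cut at C1–C5. Cathodic reduction of the exocyclic enone in the keto enone A9 would bond its β-carbon C5 to the ketone carbon C1 and give the cyclopentanol A8. This is stronger in convergence and in taking C3 from the chiral pool. It also forms the hindered C1–C5 bond and the tertiary alcohol together, with the ring B methyl already in place. Against it, C1, C5 and (on protonation of the enolate) C1′ are all set in one electrochemical step, guided only by the remote C3 and C5′. Protonation at C1′ should favour the trans ring B, which is the wrong one. The isopropenyl group of A8 must later be extended at its methylene terminus into a Z trisubstituted alkene, which is harder than olefinating a methyl ketone. A lead or mercury cathode is also a practical burden. The chosen strategy sets C5 by a chiral catalyst, C1 and C3 by substrate geometry, and ring B by a cis hydrogenation.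

Key step: step 5

## Route

Assumption: the sense of induction of the phosphoramidite in step 5 is not predicted here; the ligand antipode that gives (4R)-10 is used, both antipodes being equally available (L = (11bS)-4-[(2R,5R)-2,5-diphenylpyrrolidin-1-yl]dinaphtho[2,1-d:1′,2′-f][1,3,2]dioxaphosphepine or its enantiomer).

Remark: hydroxy ketone 26 is drawn in its open form; it equilibrates with its bridged hemiketal, and both react as the ketone under basic conditions.

Step 1
Reactants: 1 ethynyltri(propan-2-yl)silane
Product: 3 3-[tri(propan-2-yl)silyl]prop-2-ynal, via lithium [tri(propan-2-yl)silyl]acetylide 2 (not isolated)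
Conditions: n-BuLi, THF, −78 °C; DMF, −78 → 0 °C; poured into aq. KH2PO4
Reagents that add atoms: N,N-dimethylformamide, CN(C)C=O
Why: Deprotonation of the terminal alkyne and formylation of the acetylide with DMF; the buffered inverse quench frees the ynal without conjugate addition of the liberated amine.

Step 2
Reactants: 4 2-bromo-3-(trimethylsilyl)prop-1-ene; 3 3-[tri(propan-2-yl)silyl]prop-2-ynal
Product: 6 rac-1-[tri(propan-2-yl)silyl]-4-[(trimethylsilyl)methyl]pent-4-en-1-yn-3-ol, via [3-(trimethylsilyl)prop-1-en-2-yl]magnesium bromide 5 (not isolated)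
Conditions: Mg, THF, reflux; then 3, −78 → 0 °C; aq. NH4Cl
Reagents that add atoms: none
Why: Grignard formation from the vinyl bromide and 1,2-addition to the ynal; the allylsilane is untouched and the carbinol centre may be racemic because it is lost in step 5.

Step 3
Reactants: 6 rac-1-[tri(propan-2-yl)silyl]-4-[(trimethylsilyl)methyl]pent-4-en-1-yn-3-ol
Product: 7 rac-1-[tri(propan-2-yl)silyl]-4-[(trimethylsilyl)methyl]pent-4-en-1-yn-3-yl acetate
Conditions: Ac2O, pyridine, DMAP (cat.), CH2Cl2, 0 °C → rt
Reagents that add atoms: acetic anhydride, CC(=O)OC(C)=O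
Why: Standard DMAP-catalysed acetylation of a secondary alcohol; the acetate is the leaving group for ionisation in step 5.

Step 4
Reactants: 8 dimethyl propanedioate
Product: 9 dimethyl 2-methylidenepropanedioate
Conditions: (CH2O)n, Cu(OAc)2 (cat.), KOAc (cat.), AcOH, 100 °C; distilled and used fresh
Reagents that add atoms: formaldehyde (as paraformaldehyde), C=O
Why: Knoevenagel-type methylenation of the malonate; the monomer is distilled directly before use because it polymerises on standing.

Step 5
Reactants: 7 rac-1-[tri(propan-2-yl)silyl]-4-[(trimethylsilyl)methyl]pent-4-en-1-yn-3-yl acetate; 9 dimethyl 2-methylidenepropanedioate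
Product: 10 dimethyl (4R)-3-methylidene-4-{[tri(propan-2-yl)silyl]ethynyl}cyclopentane-1,1-dicarboxylate
Conditions: Pd(dba)2 (5 mol%), phosphoramidite L (10 mol%), toluene, 0 → 23 °C, slow addition of 9
Reagents that add atoms: none
Why: Zerovalent palladium carrying L ionises the allylic acetate of 7 and the acetate removes the trimethylsilyl group, giving the zwitterionic palladium–trimethylenemethane complex, so the stereocentre of racemic 7 is erased. The negative charge sits mainly on the terminus that bears the alkyne (propargylic stabilisation), and this carbon, C5, adds to the CH2 of 9 (C4) in a Michael step. The tethered malonate anion (C3) then attacks a CH2 terminus of the remaining π-allylpalladium unit (C2): ring A closes as a five-membered ring by intramolecular allylic alkylation, so the [3+2] is stepwise, and the other terminus becomes the exocyclic C6. The closest known reaction type is the palladium-catalysed trimethylenemethane cycloaddition of donor-substituted silyl acetates (cyano, aryl, vinyl, alkynyl) with alkylidene malonates under chiral phosphoramidite control. The only new stereocentre, C5, is set in the first C–C bond formation by the ligand, which blocks one face of the palladium-bound three-carbon unit; C3 stays non-stereogenic because its two esters are equal. The step needs regioselectivity for the substituted terminus, which the anion-stabilising alkyne provides, and the bulky silyl group keeps the alkyne from binding palladium. Both CH2 termini of the π-allyl unit give the same constitution, so ring closure has no regiochemical issue. Slow addition of 9 keeps its concentration low so that ring closure outruns anionic oligomerisation.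

Step 6
Reactants: 10 dimethyl (4R)-3-methylidene-4-{[tri(propan-2-yl)silyl]ethynyl}cyclopentane-1,1-dicarboxylate
Product: 11 dimethyl (3R,4S)-3-hydroxy-3-(hydroxymethyl)-4-{[tri(propan-2-yl)silyl]ethynyl}cyclopentane-1,1-dicarboxylate
Conditions: OsO4 (2 mol%), NMO, acetone/H2O, 0 °C
Reagents that add atoms: osmium tetroxide (catalytic oxygen carrier), O=[Os](=O)(=O)=O; N-methylmorpholine N-oxide, C[N+]1([O-])CCOCC1; water, O
Why: Catalytic syn-dihydroxylation of the 1,1-disubstituted alkene; the two C3 esters are identical, so the only biasing element is the alkynyl group on the adjacent C5 and the reagent should add to the opposite face. This sets C1 with OH trans and C6 cis to the C5 substituent.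

Step 7
Reactants: 11 dimethyl (3R,4S)-3-hydroxy-3-(hydroxymethyl)-4-{[tri(propan-2-yl)silyl]ethynyl}cyclopentane-1,1-dicarboxylate
Product: 13 5-hydroxy-2-oxo-6-endo-{[tri(propan-2-yl)silyl]ethynyl}-3-oxabicyclo[3.2.1]octane-1-carboxylic acid (lactone C6–O–C7 bridging C1 and C3; free CO2H on C3), via diol diacid 12 (not isolated)
Conditions: LiOH, THF/H2O, rt; HCl to pH 2; CSA (cat.), toluene, 60 °C
Reagents that add atoms: lithium hydroxide, [Li+].[OH-]
Why: Saponification, then acid-catalysed lactonisation: the C6 hydroxyl can reach only the carboxyl on its own face and forms an unstrained six-membered bridged lactone, whereas the tertiary C1 hydroxyl would have to form a strained 2-oxabicyclo[2.2.1] lactone. The two carboxyls are thereby differentiated and C3 becomes stereogenic with C7 cis to C6.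

Step 8
Reactants: 13 5-hydroxy-2-oxo-6-endo-{[tri(propan-2-yl)silyl]ethynyl}-3-oxabicyclo[3.2.1]octane-1-carboxylic acid
Product: 15 5-hydroxy-6-endo-{[tri(propan-2-yl)silyl]ethynyl}-3-oxabicyclo[3.2.1]octan-2-one, via N-acyloxypyridine-2-thione ester 14 (not isolated)
Conditions: N-hydroxypyridine-2-thione, DCC, DMAP (cat.), CH2Cl2, dark, rt; then t-BuSH, hν (tungsten lamp), rt
Reagents that add atoms: none
Why: Barton reductive decarboxylation; the bridgehead radical at C3 forms without the planar enolate that a Krapcho reaction would need and takes hydrogen from the thiol. The bridge leaves only one position for the new C3–H, so C3 is fixed with C7 cis to C6 and to the C5 substituent.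

Step 9
Reactants: 15 5-hydroxy-6-endo-{[tri(propan-2-yl)silyl]ethynyl}-3-oxabicyclo[3.2.1]octan-2-one
Product: 16 6-endo-ethynyl-5-hydroxy-3-oxabicyclo[3.2.1]octan-2-one
Conditions: TBAF, AcOH, THF, 0 °C → rt
Reagents that add atoms: none
Why: Fluoride cleaves the alkynyl C–Si bond; acetic acid buffering protects the lactone from basic opening.

Step 10
Reactants: 16 6-endo-ethynyl-5-hydroxy-3-oxabicyclo[3.2.1]octan-2-one
Product: 17 6-endo-ethynyl-5-[(triethylsilyl)oxy]-3-oxabicyclo[3.2.1]octan-2-one
Conditions: TESOTf, 2,6-lutidine, CH2Cl2, −78 → 0 °C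
Reagents that add atoms: triethylsilyl trifluoromethanesulfonate, CC[Si](CC)(CC)OS(=O)(=O)C(F)(F)F
Why: Silyl triflate silylation of the hindered tertiary alcohol; the bulky ether later shields the C1 side of the enone in step 14.

Step 11
Reactants: 17 6-endo-ethynyl-5-[(triethylsilyl)oxy]-3-oxabicyclo[3.2.1]octan-2-one
Product: 18 2-{2-oxo-5-[(triethylsilyl)oxy]-3-oxabicyclo[3.2.1]octan-6-endo-yl}acetaldehyde
Conditions: [CpRu(MeCN)3]PF6 (5 mol%), 5,5′-bis(trifluoromethyl)-2,2′-bipyridine (5 mol%), NMP/H2O, 25 °C
Reagents that add atoms: water, O
Why: Ruthenium-catalysed anti-Markovnikov hydration of the terminal alkyne through a vinylidene complex; neutral conditions leave lactone and silyl ether intact, and C5 is β to the new carbonyl and cannot epimerise.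

Step 12
Reactants: 18 2-{2-oxo-5-[(triethylsilyl)oxy]-3-oxabicyclo[3.2.1]octan-6-endo-yl}acetaldehyde; 19 but-3-en-2-one
Product: 20 1-{2-oxo-5-[(triethylsilyl)oxy]-3-oxabicyclo[3.2.1]octan-6-endo-yl}hexane-2,5-dione
Conditions: 3-benzyl-5-(2-hydroxyethyl)-4-methylthiazolium chloride (20 mol%), Et3N, dioxane, 70 °C
Reagents that add atoms: none
Why: Stetter reaction: the thiazolylidene turns the aldehyde into an acyl anion equivalent (Breslow intermediate) that adds 1,4 to the enone and forms the C2′–C3′ bond.

Step 13
Reactants: 20 1-{2-oxo-5-[(triethylsilyl)oxy]-3-oxabicyclo[3.2.1]octan-6-endo-yl}hexane-2,5-dione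
Product: 21 6-endo-(2-methyl-5-oxocyclopent-1-en-1-yl)-5-[(triethylsilyl)oxy]-3-oxabicyclo[3.2.1]octan-2-one
Conditions: KOt-Bu (0.3 equiv), t-BuOH, 40 °C
Reagents that add atoms: none
Why: Intramolecular aldol condensation of the 1,4-diketone: reversible aldol addition followed by dehydration funnels to the conjugated 2,3-disubstituted cyclopentenone (C1′ onto C5′), as in jasmone-type annulations. The non-aqueous base spares the lactone.

Step 14
Reactants: 21 6-endo-(2-methyl-5-oxocyclopent-1-en-1-yl)-5-[(triethylsilyl)oxy]-3-oxabicyclo[3.2.1]octan-2-one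
Product: 22 6-endo-[(1S,2R)-2-methyl-5-oxocyclopentyl]-5-[(triethylsilyl)oxy]-3-oxabicyclo[3.2.1]octan-2-one (C1′ S; C5′ R; ring B cis)
Conditions: H2 (3 atm), 10% Pd/C, EtOAc, rt
Reagents that add atoms: none
Why: Syn addition of hydrogen on the palladium surface makes C1′–H and C5′–H cis. Allylic 1,3-strain holds C5–H in the enone plane next to the C5′ methyl, so the quaternary C1 with its silyl ether covers one face and hydrogen should arrive from the C4 side, which corresponds to 1′S,5′R. Neutral solvent avoids epimerisation to the trans ketone.

Step 15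
Reactants: 22 6-endo-[(1S,2R)-2-methyl-5-oxocyclopentyl]-5-[(triethylsilyl)oxy]-3-oxabicyclo[3.2.1]octan-2-one
Product: 23 5-hydroxy-6-endo-[(1S,2R)-2-methyl-5-oxocyclopentyl]-3-oxabicyclo[3.2.1]octan-2-one
Conditions: HF·pyridine, pyridine, THF, 0 °C → rt
Reagents that add atoms: none
Why: Buffered fluoride desilylation; the silyl ether is removed now because a C6 alkoxide formed in steps 17 and 19 would otherwise pull it from O1 to O6 by 1,2-migration.

Step 16
Reactants: 23 5-hydroxy-6-endo-[(1S,2R)-2-methyl-5-oxocyclopentyl]-3-oxabicyclo[3.2.1]octan-2-one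
Product: 25 6-endo-{(1S,5R)-2-[(tert-butyldimethylsilyl)oxy]-5-methylcyclopent-2-en-1-yl}-5-hydroxy-3-oxabicyclo[3.2.1]octan-2-one, via dilithium alkoxide enolate 24 (not isolated)
Conditions: LiN(iPr)2 (2.2 equiv), THF, −78 °C (ketone added to base); TBSCl, DMPU, −78 → 0 °C
Reagents that add atoms: tert-butyl(chloro)dimethylsilane, CC(C)(C)[Si](C)(C)Cl
Why: Kinetic deprotonation at the unhindered C3′H2 and O-silylation of the enolate; the hindered tertiary lithium alkoxide does not react with the silyl chloride and the lactone has no enolisable hydrogen. The enol ether masks the ketone, blocks epimerisation at C1′ and is the substrate for step 21.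

Step 17
Reactants: 25 6-endo-{(1S,5R)-2-[(tert-butyldimethylsilyl)oxy]-5-methylcyclopent-2-en-1-yl}-5-hydroxy-3-oxabicyclo[3.2.1]octan-2-one
Product: 26 methyl ketone: ring A with C1–OH; C6H2OH; C3–C(=O)CH3; ring B as its enol silyl ether (open tautomer of the bridged hemiketal)
Conditions: MeLi (2.3 equiv), THF, −78 °C; aq. NH4Cl at −78 °C
Reagents that add atoms: methyllithium, [Li]C
Why: Mono-addition of the organolithium to the lactone: after deprotonation of the hydroxyl the tetrahedral lithium hemiketal persists at −78 °C, so a second addition is suppressed, and cold quench releases the hydroxy ketone. The silyl enol ether is inert at this temperature.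

Step 18
Reactants: 27 5-bromo-2-methylpent-2-ene
Product: 28 (4-methylpent-3-en-1-yl)triphenylphosphonium bromide
Conditions: PPh3, MeCN, reflux
Reagents that add atoms: triphenylphosphine, c1ccc(cc1)P(c1ccccc1)c1ccccc1
Why: SN2 quaternisation of the phosphine by the primary bromide.

Step 19
Reactants: 28 (4-methylpent-3-en-1-yl)triphenylphosphonium bromide; 26 methyl ketone (C1–OH; C6H2OH; C3–C(=O)CH3)
Product: 30 diol with the (7Z)-C7(CH3)=C8H–C9H2–C10H=C11(CH3)2 side chain on C3; C1–OH; C6H2OH; ring B as its enol silyl ether, via phosphorus ylide 29 (not isolated)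
Conditions: KN(SiMe3)2 (4 equiv), 28 (4.2 equiv), THF, 0 °C; then 26, −78 °C → rt
Reagents that add atoms: none
Why: Wittig olefination with a non-stabilised ylide under lithium-free conditions; kinetic oxaphosphetane formation places the ylide substituent cis to the larger ketone substituent (ring A), which is the Z alkene. Excess ylide covers the two hydroxyls, and the minor E isomer is removed on AgNO3-impregnated silica.

Step 20
Reactants: 30 diol with the (7Z) skipped-diene side chain
Product: 31 C6 acetate of 30 (C1–OH free; ring B as its enol silyl ether)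
Conditions: Ac2O (1.5 equiv), pyridine, DMAP (5 mol%), CH2Cl2, 0 °C
Reagents that add atoms: acetic anhydride, CC(=O)OC(C)=O
Why: Acetylation of the primary hydroxyl; the hindered tertiary C1 hydroxyl does not react under these conditions and the silyl enol ether is stable to amine bases.

Step 21
Reactants: 31 C6 acetate with ring B as its enol silyl ether
Product: 32 deoxy precursor: [(1R,3S,5S)-1-hydroxy-5-[(1S,5R)-5-methyl-2-oxocyclopent-3-en-1-yl]-3-[(2Z)-6-methylhepta-2,5-dien-2-yl]cyclopentyl]methyl acetate
Conditions: Pd(OAc)2 (1.2 equiv), MeCN, 40 °C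
Reagents that add atoms: none
Why: Saegusa–Ito oxidation: divalent palladium converts the silyl enol ether into a C3′-bound palladium enolate, and β-hydride elimination from C4′ gives the C3′=C4′ enone. C1′ is not touched, and the acetate and free tertiary alcohol are compatible.

Step 22
Reactants: 32 deoxy precursor
Product: 33 [(1R,3S,5S)-3-[(2Z,4E)-6-hydroperoxy-6-methylhepta-2,4-dien-2-yl]-1-hydroxy-5-[(1S,5R)-5-methyl-2-oxocyclopent-3-en-1-yl]cyclopentyl]methyl acetate
Conditions: O2, visible light, 5,10,15,20-tetraphenylporphyrin (cat.), CH2Cl2, −20 °C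
Reagents that add atoms: dioxygen, O=O
Why: Schenck ene reaction of singlet oxygen at the electron-rich terminal trisubstituted alkene: oxygen bonds to C11, hydrogen is taken from the doubly allylic C9 and the double bond shifts to C9=C10 (E), giving the conjugated diene. The electron-poor enone is inert, and regioisomeric hydroperoxides are removed by chromatography.

## Compound list

1 | ethynyltri(propan-2-yl)silane | C#C[Si](C(C)C)(C(C)C)C(C)C | starting material
2 | lithium [tri(propan-2-yl)silyl]acetylide | [Li]C#C[Si](C(C)C)(C(C)C)C(C)C | intermediate (not isolated)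
3 | 3-[tri(propan-2-yl)silyl]prop-2-ynal | O=CC#C[Si](C(C)C)(C(C)C)C(C)C | intermediate
4 | 2-bromo-3-(trimethylsilyl)prop-1-ene | C=C(Br)C[Si](C)(C)C | starting material
5 | [3-(trimethylsilyl)prop-1-en-2-yl]magnesium bromide | C=C(C[Si](C)(C)C)[Mg]Br | intermediate (not isolated)
6 | rac-1-[tri(propan-2-yl)silyl]-4-[(trimethylsilyl)methyl]pent-4-en-1-yn-3-ol | C=C(C[Si](C)(C)C)C(O)C#C[Si](C(C)C)(C(C)C)C(C)C | intermediate
7 | rac-1-[tri(propan-2-yl)silyl]-4-[(trimethylsilyl)methyl]pent-4-en-1-yn-3-yl acetate | C=C(C[Si](C)(C)C)C(OC(C)=O)C#C[Si](C(C)C)(C(C)C)C(C)C | intermediate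
8 | dimethyl propanedioate | COC(=O)CC(=O)OC | starting material
9 | dimethyl 2-methylidenepropanedioate | C=C(C(=O)OC)C(=O)OC | intermediate
10 | dimethyl (4R)-3-methylidene-4-{[tri(propan-2-yl)silyl]ethynyl}cyclopentane-1,1-dicarboxylate | C=C1CC(C(=O)OC)(C(=O)OC)C[C@H]1C#C[Si](C(C)C)(C(C)C)C(C)C | intermediate
11 | dimethyl (3R,4S)-3-hydroxy-3-(hydroxymethyl)-4-{[tri(propan-2-yl)silyl]ethynyl}cyclopentane-1,1-dicarboxylate (OH trans to alkynyl) | OC[C@@]1(O)CC(C(=O)OC)(C(=O)OC)C[C@H]1C#C[Si](C(C)C)(C(C)C)C(C)C | intermediate
12 | (3R,4S)-3-hydroxy-3-(hydroxymethyl)-4-{[tri(propan-2-yl)silyl]ethynyl}cyclopentane-1,1-dicarboxylic acid | OC[C@@]1(O)CC(C(=O)O)(C(=O)O)C[C@H]1C#C[Si](C(C)C)(C(C)C)C(C)C | intermediate (not isolated)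
13 | 5-hydroxy-2-oxo-6-endo-{[tri(propan-2-yl)silyl]ethynyl}-3-oxabicyclo[3.2.1]octane-1-carboxylic acid (lactone C6–O–C7; CO2H on C3; C1, C5 as in 33) | O=C1OC[C@@]2(O)C[C@]1(C(=O)O)C[C@H]2C#C[Si](C(C)C)(C(C)C)C(C)C | intermediate
14 | N-acyloxypyridine-2-thione (Barton) ester of 13 | O=C1OC[C@@]2(O)C[C@]1(C(=O)ON3C=CC=CC3=S)C[C@H]2C#C[Si](C(C)C)(C(C)C)C(C)C | intermediate (not isolated)
15 | 5-hydroxy-6-endo-{[tri(propan-2-yl)silyl]ethynyl}-3-oxabicyclo[3.2.1]octan-2-one (C1, C3, C5 as in 33) | O=C1OC[C@@]2(O)C[C@@H]1C[C@H]2C#C[Si](C(C)C)(C(C)C)C(C)C | intermediate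
16 | 6-endo-ethynyl-5-hydroxy-3-oxabicyclo[3.2.1]octan-2-one | O=C1OC[C@@]2(O)C[C@@H]1C[C@H]2C#C | intermediate
17 | 6-endo-ethynyl-5-[(triethylsilyl)oxy]-3-oxabicyclo[3.2.1]octan-2-one | O=C1OC[C@@]2(O[Si](CC)(CC)CC)C[C@@H]1C[C@H]2C#C | intermediate
18 | 2-{2-oxo-5-[(triethylsilyl)oxy]-3-oxabicyclo[3.2.1]octan-6-endo-yl}acetaldehyde | O=C1OC[C@@]2(O[Si](CC)(CC)CC)C[C@@H]1C[C@H]2CC=O | intermediate
19 | but-3-en-2-one | CC(=O)C=C | starting material
20 | 1-{2-oxo-5-[(triethylsilyl)oxy]-3-oxabicyclo[3.2.1]octan-6-endo-yl}hexane-2,5-dione | O=C1OC[C@@]2(O[Si](CC)(CC)CC)C[C@@H]1C[C@H]2CC(=O)CCC(C)=O | intermediate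
21 | 6-endo-(2-methyl-5-oxocyclopent-1-en-1-yl)-5-[(triethylsilyl)oxy]-3-oxabicyclo[3.2.1]octan-2-one | O=C1OC[C@@]2(O[Si](CC)(CC)CC)C[C@@H]1C[C@H]2C1=C(C)CCC1=O | intermediate
22 | 6-endo-[(1S,2R)-2-methyl-5-oxocyclopentyl]-5-[(triethylsilyl)oxy]-3-oxabicyclo[3.2.1]octan-2-one (ring B cis) | O=C1OC[C@@]2(O[Si](CC)(CC)CC)C[C@@H]1C[C@H]2[C@H]1C(=O)CC[C@H]1C | intermediate
23 | 5-hydroxy-6-endo-[(1S,2R)-2-methyl-5-oxocyclopentyl]-3-oxabicyclo[3.2.1]octan-2-one | O=C1OC[C@@]2(O)C[C@@H]1C[C@H]2[C@H]1C(=O)CC[C@H]1C | intermediate
24 | dilithium C1-alkoxide C2′-enolate of 23 | O=C1OC[C@@]2(O[Li])C[C@@H]1C[C@H]2[C@H]1C(O[Li])=CC[C@H]1C | intermediate (not isolated)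
25 | 6-endo-{(1S,5R)-2-[(tert-butyldimethylsilyl)oxy]-5-methylcyclopent-2-en-1-yl}-5-hydroxy-3-oxabicyclo[3.2.1]octan-2-one | O=C1OC[C@@]2(O)C[C@@H]1C[C@H]2[C@H]1C(O[Si](C)(C)C(C)(C)C)=CC[C@H]1C | intermediate
26 | methyl ketone: ring A with C1–OH, C6H2OH, C3–C(=O)CH3 (cis to C6 and to ring B); ring B as its tert-butyldimethylsilyl enol ether; open tautomer of the bridged hemiketal | OC[C@@]1(O)C[C@@H](C(C)=O)C[C@H]1[C@H]1C(O[Si](C)(C)C(C)(C)C)=CC[C@H]1C | intermediate
27 | 5-bromo-2-methylpent-2-ene | CC(C)=CCCBr | starting material
28 | (4-methylpent-3-en-1-yl)triphenylphosphonium bromide | CC(C)=CCC[P+](c1ccccc1)(c1ccccc1)c1ccccc1.[Br-] | intermediate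
29 | (4-methylpent-3-en-1-ylidene)triphenylphosphorane | CC(C)=CCC=P(c1ccccc1)(c1ccccc1)c1ccccc1 | intermediate (not isolated)
30 | diol: ring A with C1–OH, C6H2OH and the (2Z)-6-methylhepta-2,5-dien-2-yl chain on C3; ring B as its tert-butyldimethylsilyl enol ether | OC[C@@]1(O)C[C@@H](/C(C)=C\CC=C(C)C)C[C@H]1[C@H]1C(O[Si](C)(C)C(C)(C)C)=CC[C@H]1C | intermediate
31 | C6 acetate of 30 | CC(=O)OC[C@@]1(O)C[C@@H](/C(C)=C\CC=C(C)C)C[C@H]1[C@H]1C(O[Si](C)(C)C(C)(C)C)=CC[C@H]1C | intermediate
32 | [(1R,3S,5S)-1-hydroxy-5-[(1S,5R)-5-methyl-2-oxocyclopent-3-en-1-yl]-3-[(2Z)-6-methylhepta-2,5-dien-2-yl]cyclopentyl]methyl acetate | CC(=O)OC[C@@]1(O)C[C@@H](/C(C)=C\CC=C(C)C)C[C@H]1[C@H]1C(=O)C=C[C@H]1C | intermediate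
33 | [(1R,3S,5S)-3-[(2Z,4E)-6-hydroperoxy-6-methylhepta-2,4-dien-2-yl]-1-hydroxy-5-[(1S,5R)-5-methyl-2-oxocyclopent-3-en-1-yl]cyclopentyl]methyl acetate | CC(=O)OC[C@@]1(O)C[C@@H](/C(C)=C\C=C\C(C)(C)OO)C[C@H]1[C@H]1C(=O)C=C[C@H]1C | target

## Step count and least certain steps

Total: 22 steps. Longest linear sequence: 20 steps (steps 1–3, 5–17 and 19–22, from 1 to 33); steps 4 and 18 are one-step side branches.

**Step 5 (key step).** The most likely failure is anionic oligomerisation of the very electrophilic acceptor 9, started by the zwitterion or by acetate before the ring closes. Lesser risks are ionisation of the doubly activated acetate towards an allenylpalladium species and an insufficient enantiomeric ratio at C5. Fallback: from 7, the cycloaddition is run with methyl acrylate, a well-behaved acceptor for this reaction class, under the same catalyst. It should give the monoester methyl (4R)-3-methylidene-4-{[tri(propan-2-yl)silyl]ethynyl}cyclopentane-1-carboxylate F1 as a mixture of C3 epimers. Dihydroxylation as in step 6 gives the diol ester F2. Treatment with catalytic KOt-Bu in THF (or DBU in hot toluene) epimerises the ester and traps the cis epimer as the bridged lactone, so both epimers converge on 15. This gives up the non-stereogenic C3 of the gem-diester but sets C3 by the same bridge and skips 11–14.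

**Step 6.** The alkynyl group is slim, so facial discrimination by the C5 substituent may be modest and part of the material may be hydroxylated on the wrong face. Fallback: the diastereomers are separated and the C1 epimer, dimethyl (3S,4S)-3-hydroxy-3-(hydroxymethyl)-4-{[tri(propan-2-yl)silyl]ethynyl}cyclopentane-1,1-dicarboxylate F3, is recycled by Corey–Winter olefination. 1,1′-Thiocarbonyldiimidazole gives the cyclic thionocarbonate F4, and trimethyl phosphite at reflux returns alkene 10 for another pass.

**Step 14.** Hydrogen may add to both faces of the enone if the rotamer about C5–C1′ is less biased than assumed, and the cis ketone may partly epimerise on the catalyst. Fallback with reagent control: from 21, CBS reduction with (S)-2-methyl-CBS-oxazaborolidine and BH3·SMe2 should give the (2′R)-allylic alcohol F5. Hydroxyl-directed hydrogenation with [Ir(cod)(PCy3)(py)]PF6 in CH2Cl2 delivers both hydrogens syn to that hydroxyl and gives the saturated alcohol F6 with C1′ and C5′ as required. Dess–Martin oxidation returns to 22. The silyl ether on C1 keeps the tertiary oxygen from competing as a directing group.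

**Step 19.** The Wittig reaction may give too much of the E isomer, and the basic ylide may enolise the ketone towards C3. Fallback by stereospecific carbometalation: from 25, DIBAL at −78 °C gives the lactol F7 and the Ohira–Bestmann reagent (K2CO3, MeOH) gives the terminal alkyne diol F8. Deprotonation (n-BuLi, 3.3 equiv) and paraformaldehyde give the propargylic alcohol F9. Alkoxide-directed iron-catalysed syn-carbomagnesiation (MeMgBr, Fe(acac)3, THF) places the methyl on C7 and leaves the ring cis to C9, giving the (Z)-allylic alcohol F10. Corey–Kim chlorination (NCS, Me2S), selective for the allylic hydroxyl, gives the (Z)-allylic chloride F11. Copper-catalysed coupling with 2-methylprop-1-enylmagnesium bromide (CuI cat., THF, −20 °C) at the primary carbon returns to 30.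

**Step 22.** Singlet oxygen can also abstract hydrogen from the methyl cis to C9 (giving a secondary hydroperoxide) or attack the C7=C8 alkene, so a mixture of regioisomeric hydroperoxides is expected and the share of 33 may be low. Fallback by a different selectivity principle: from 32, radical-chain autoxidation with triplet oxygen and N-hydroxyphthalimide as chain carrier and hydrogen donor (MeCN, 30 °C, azo initiator) abstracts only the weakest C–H bond, the doubly allylic C9–H. Oxygen is then trapped at the termini of the pentadienyl radical, with C11 the less hindered one. This leads directly to 33 and excludes abstraction from the methyl groups.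

## Further compounds

F1 | step 5 | methyl (4R)-3-methylidene-4-{[tri(propan-2-yl)silyl]ethynyl}cyclopentane-1-carboxylate (both C1 epimers) | C=C1CC(C(=O)OC)C[C@H]1C#C[Si](C(C)C)(C(C)C)C(C)C
F2 | step 5 | methyl (3R,4S)-3-hydroxy-3-(hydroxymethyl)-4-{[tri(propan-2-yl)silyl]ethynyl}cyclopentane-1-carboxylate (both C1 epimers) | OC[C@@]1(O)CC(C(=O)OC)C[C@H]1C#C[Si](C(C)C)(C(C)C)C(C)C
F3 | step 6 | dimethyl (3S,4S)-3-hydroxy-3-(hydroxymethyl)-4-{[tri(propan-2-yl)silyl]ethynyl}cyclopentane-1,1-dicarboxylate | OC[C@]1(O)CC(C(=O)OC)(C(=O)OC)C[C@H]1C#C[Si](C(C)C)(C(C)C)C(C)C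
F4 | step 6 | cyclic thionocarbonate of F3 (spiro 2-thioxo-1,3-dioxolane on the cyclopentane) | S=C1OC[C@]2(O1)CC(C(=O)OC)(C(=O)OC)C[C@H]2C#C[Si](C(C)C)(C(C)C)C(C)C
F5 | step 14 | 6-endo-[(5R)-5-hydroxy-2-methylcyclopent-1-en-1-yl]-5-[(triethylsilyl)oxy]-3-oxabicyclo[3.2.1]octan-2-one | O=C1OC[C@@]2(O[Si](CC)(CC)CC)C[C@@H]1C[C@H]2C1=C(C)CC[C@H]1O
F6 | step 14 | 6-endo-[(1S,2R,5R)-5-hydroxy-2-methylcyclopentyl]-5-[(triethylsilyl)oxy]-3-oxabicyclo[3.2.1]octan-2-one (OH cis to the ring B hydrogens at C1′ and C5′) | O=C1OC[C@@]2(O[Si](CC)(CC)CC)C[C@@H]1C[C@H]2[C@H]1[C@H](O)CC[C@H]1C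
F7 | step 19 | bridged lactol from 25 (C7 hemiacetal, both anomers; C1–OH; ring B as its silyl enol ether) | OC1OC[C@@]2(O)C[C@@H]1C[C@H]2[C@H]1C(O[Si](C)(C)C(C)(C)C)=CC[C@H]1C
F8 | step 19 | terminal alkyne diol (C3–C≡CH; C1–OH; C6H2OH; ring B as its silyl enol ether) | OC[C@@]1(O)C[C@@H](C#C)C[C@H]1[C@H]1C(O[Si](C)(C)C(C)(C)C)=CC[C@H]1C
F9 | step 19 | propargylic alcohol (C3–C≡C–CH2OH; C1–OH; C6H2OH) | OC[C@@]1(O)C[C@@H](C#CCO)C[C@H]1[C@H]1C(O[Si](C)(C)C(C)(C)C)=CC[C@H]1C
F10 | step 19 | (Z)-allylic alcohol (C3–C(CH3)=CH–CH2OH with ring cis to CH2OH; C1–OH; C6H2OH) | OC[C@@]1(O)C[C@@H](/C(C)=C\CO)C[C@H]1[C@H]1C(O[Si](C)(C)C(C)(C)C)=CC[C@H]1C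
F11 | step 19 | (Z)-allylic chloride (C3–C(CH3)=CH–CH2Cl; C1–OH; C6H2OH) | OC[C@@]1(O)C[C@@H](/C(C)=C\CCl)C[C@H]1[C@H]1C(O[Si](C)(C)C(C)(C)C)=CC[C@H]1C
F0 | step 22 | none | none
A1 | alternative 1 | methylthiomethyl-protected deoxy precursor with ring B complete | CC(=O)OC[C@@]1(OCSC)C[C@@H](/C(C)=C\CC=C(C)C)C[C@H]1[C@H]1C(=O)C=C[C@H]1C
A2 | alternative 1 | (Z)-prop-1-enyl precursor on C5 with the methylthiomethyl ether on the C1 oxygen | CC(=O)OC[C@@]1(OCSC)C[C@@H](/C(C)=C\CC=C(C)C)C[C@H]1/C=C\C
A3 | alternative 1 | ethyne | C#C
A4 | alternative 1 | carbon monoxide | [C-]#[O+]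
A5 | alternative 2 | cyclopentene with C3 ethyl ester, C1 acetoxy and methyl ester, and the (5-methylfuran-2-yl)methyl group on C5 | CCOC(=O)C1=C[C@@H](Cc2ccc(C)o2)[C@@](OC(C)=O)(C(=O)OC)C1
A6 | alternative 2 | ethyl 5-(5-methylfuran-2-yl)penta-2,3-dienoate | CCOC(=O)C=C=CCc1ccc(C)o1
A7 | alternative 2 | methyl 2-(acetyloxy)prop-2-enoate | C=C(OC(C)=O)C(=O)OC
A8 | alternative 3 | ring A cyclopentanol with C3 isopropenyl, C6 silyl ether and the saturated ring B ketone on C5 | CC(C)(C)[Si](C)(C)OC[C@@]1(O)C[C@@H](C(C)=C)C[C@H]1[C@H]1C(=O)CC[C@H]1C
A9 | alternative 3 | acyclic keto enone (C1 ketone with C6 silyl ether; exocyclic enone C5=C1′ on the ring B cyclopentanone) | CC(C)(C)[Si](C)(C)OCC(=O)C[C@@H](C(C)=C)CC=C1C(=O)CC[C@H]1C
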